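**Retrosynthetic overview**

1. Locants are those of the azulene core of the target: five-membered ring C1–C2–C3–C3a–C8a, seven-membered ring C3a–C4–C5–C6–C7–C8–C8a; α is the face of H-3a, O-4 and O-8, β that of the 8a-methyl and the 3-OH.
2. Endgame: the O8-acetate and O4-anisoate are disconnected first, then the isopropyl group from C3 (α-face organocerium addition to a C3 ketone); this leaves the C3-ketal of a trans-fused 4α,8α-diol.
3. H-3a and HO-4 are traced to one syn addition across a C3a=C4 olefin, delivered from O8 through a silicon tether (intramolecular hydrosilylation, Tamao oxidation); this leads back to a 3a(4),6-dien-8α-ol.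
4. Enabling feature: in the seven-membered ring the C6=C7 olefin lies between C5H2 and the C8 carbinol, which is bonded to the quaternary ring-fusion carbon C8a. With C3a=C4 as a second olefin the ring is a cyclohepta-1,4-diene, the retron of a cis-divinylcyclopropane rearrangement that forms C8–C8a and breaks a C4–C6 cyclopropane bond; one vinyl arm is C3a=C8a of a cyclopentene, the other an (E)-alkenylboronate (latent C8–O).
5. Ring order: cyclopentene (bought as a bromo enone), then a temporary cyclopropane (ligand-controlled Simmons–Smith reaction on a (Z)-dienol from a Suzuki coupling, the only reagent-controlled stereo-event), then the seven-membered ring last by 3→7 ring expansion.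

Key step: step 7

Assumption: with the (4R,5R)-dioxaborolane ligand CH2 is delivered in the facial sense known for cinnamyl alcohol (→ (1S,2S)-product), independent of olefin substitution; if the sense proves opposite, the (4S,5S)-ligand is used.

**Route**

Step 1
Reactants: 1 prop-2-yn-1-ol
Product: 3 (Z)-3-iodo-2-methylprop-2-en-1-ol, via alkenylmagnesium alkoxide 2 (not isolated)
Conditions: MeMgBr (2.5 equiv), CuI (10 mol%), THF, −10 °C → rt; then I2, −78 °C → rt
Reagents that add atoms: methylmagnesium bromide, C[Mg]Br; iodine, II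
Why: Copper-catalysed anti-carbomagnesiation of the propargylic alkoxide puts methyl on C2 and magnesium on C3 in a five-membered chelate, and iodinolysis of the C–Mg bond with retention gives only the Z-iodoalkene (I cis to CH2OH).

Step 2
Reactants: 4 2-bromo-3-methylcyclopent-2-en-1-one
Product: 5 6-bromo-7-methyl-1,4-dioxaspiro[4.4]non-6-ene
Conditions: ethylene glycol, p-TsOH (cat.), benzene, reflux (Dean–Stark)
Reagents that add atoms: ethylene glycol, OCCO
Why: Acid-catalysed ketalisation with azeotropic removal of water, the standard entry to α-keto vinyl anion equivalents from 2-bromocycloalkenones; the olefin stays between the bromo- and methyl-bearing carbons.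

Step 3
Reactants: 5 6-bromo-7-methyl-1,4-dioxaspiro[4.4]non-6-ene; 3 (Z)-3-iodo-2-methylprop-2-en-1-ol
Product: 8 (2Z)-2-methyl-3-(7-methyl-1,4-dioxaspiro[4.4]non-6-en-6-yl)prop-2-en-1-ol, via alkenyllithium 6 (not isolated), via lithium triisopropyl borate 7 (not isolated)
Conditions: n-BuLi, THF, −78 °C; B(Oi-Pr)3, −78 °C → rt; then 3, Pd(dppf)Cl2 (cat.), aq. K3PO4, 50 °C
Reagents that add atoms: none
Why: Bromine–lithium exchange, trapping as the triisopropyl borate and in-situ Suzuki–Miyaura coupling join the two sp2 carbons with retention of the Z geometry of 3, so CH2OH ends cis to the cyclopentenyl group as the later cyclopropane requires; the free hydroxyl is tolerated in the aqueous basic medium.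

Step 4
Reactants: 8 (2Z)-2-methyl-3-(7-methyl-1,4-dioxaspiro[4.4]non-6-en-6-yl)prop-2-en-1-ol
Product: 9 [(1S,2R)-1-methyl-2-(7-methyl-1,4-dioxaspiro[4.4]non-6-en-6-yl)cyclopropyl]methanol
Conditions: Et2Zn, CH2I2, DME; (4R,5R)-2-butyl-N,N,N′,N′-tetramethyl-1,3,2-dioxaborolane-4,5-dicarboxamide (1.2 equiv), CH2Cl2, −10 °C → rt
Reagents that add atoms: diiodomethane, ICI
Why: Hydroxyl-directed Simmons–Smith cyclopropanation under control of the chiral dioxaborolane (Charette variant) adds CH2 stereospecifically syn to the allylic-alcohol olefin only (the tetrasubstituted ring olefin is neither directed nor reactive); the ligand chooses the olefin face and thereby both cyclopropane stereocentres (1S,2R), and the Z geometry of 8 fixes the cis relation of CH2OH and cyclopentenyl.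

Step 5
Reactants: 9 [(1S,2R)-1-methyl-2-(7-methyl-1,4-dioxaspiro[4.4]non-6-en-6-yl)cyclopropyl]methanol
Product: 10 (1S,2R)-1-methyl-2-(7-methyl-1,4-dioxaspiro[4.4]non-6-en-6-yl)cyclopropane-1-carbaldehyde
Conditions: Dess–Martin periodinane, pyridine, CH2Cl2, 0 °C → rt
Reagents that add atoms: none
Why: Dess–Martin oxidation under buffered conditions gives the aldehyde without touching ketal or cyclopropane; the α-carbon is quaternary, so it cannot epimerise.

Step 6
Reactants: 10 (1S,2R)-1-methyl-2-(7-methyl-1,4-dioxaspiro[4.4]non-6-en-6-yl)cyclopropane-1-carbaldehyde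
Product: 11 4,4,5,5-tetramethyl-2-{(E)-2-[(1R,2R)-1-methyl-2-(7-methyl-1,4-dioxaspiro[4.4]non-6-en-6-yl)cyclopropyl]ethenyl}-1,3,2-dioxaborolane
Conditions: CrCl2 (8 equiv), Cl2CHBpin, LiI, THF, rt
Reagents that add atoms: 2-(dichloromethyl)-4,4,5,5-tetramethyl-1,3,2-dioxaborolane, ClC(Cl)B1OC(C)(C)C(C)(C)O1
Why: Takai–Utimoto boron olefination: the gem-dichromium species adds to the aldehyde (ketal untouched) and eliminates to the E-alkenylboronate selectively at room temperature, below the onset of rearrangement of this hindered divinylcyclopropane.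

Step 7
Reactants: 11 4,4,5,5-tetramethyl-2-{(E)-2-[(1R,2R)-1-methyl-2-(7-methyl-1,4-dioxaspiro[4.4]non-6-en-6-yl)cyclopropyl]ethenyl}-1,3,2-dioxaborolane
Product: 13 (8R,8aS)-3,3-(ethylenedioxy)-6,8a-dimethyl-1,2,3,5,8,8a-hexahydroazulen-8-ol, via allylboronate 12 (not isolated)
Conditions: toluene, 100 °C (sealed tube); then 30% H2O2, 3 M NaOH, THF, 0 °C
Reagents that add atoms: hydrogen peroxide, OO
Why: Heating brings the cis-divinylcyclopropane into the endo,endo boat conformer, and a concerted [3,3] shift (cis-divinylcyclopropane–cycloheptadiene rearrangement, closest precedents being those that build a ring-fusion quaternary carbon from a 2-methylcycloalkenyl arm and those of E-heteroatom-substituted vinyl arms) breaks the C4–C6 cyclopropane bond and forms C8–C8a, driven by release of three-ring strain. The seven-membered ring is thus closed by a 3→7 ring enlargement through a boat transition state, the only array that gives the two cis ring olefins C3a=C4 and C6=C7. C8a is controlled by the cyclopropane stereocentres of step 4: the cyclopentene can bond only through the face lying over the three-membered ring, so that configuration is relayed suprafacially. C8 is controlled by the E geometry of the alkenylboronate: boron sits outside and H inside the boat, whereas the 8a-methyl is the inside group of the other terminus, so boron ends trans to that methyl, and oxidation of the allylic C–B bond with retention gives the 8α-alcohol. The step needs the cis relation of the two arms (secured by the Z-olefin of 8 and the stereospecific cyclopropanation), a temperature that overcomes the inside methyl yet stays below one-centre epimerisation of the cyclopropane, and no carbonyl for the allylboronate to attack, which the ketal guarantees.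

Step 8
Reactants: 13 (8R,8aS)-3,3-(ethylenedioxy)-6,8a-dimethyl-1,2,3,5,8,8a-hexahydroazulen-8-ol
Product: 16 (3aS,4S,8R,8aS)-3,3-(ethylenedioxy)-6,8a-dimethyl-1,2,3,3a,4,5,8,8a-octahydroazulene-4,8-diol, via dimethylsilyl ether 14 (not isolated), via cyclic siloxane 15 (not isolated)
Conditions: HMe2SiCl, Et3N, DMAP (cat.), CH2Cl2, 0 °C; then Karstedt catalyst (Pt2(dvds)3, cat.), toluene, 60 °C; then KF, KHCO3, 30% H2O2, THF/MeOH, rt
Reagents that add atoms: hydrogen peroxide, OO
Why: After silylation of the only hydroxyl, platinum-catalysed intramolecular hydrosilylation (Tamao type, syn addition of Si–H) puts silicon on the less substituted C4 and hydrogen on C3a of the homoallylic C3a=C4 olefin in the 6-endo, anti-Markovnikov mode from the α-face on which the O8 tether sits (the allylic C6=C7 olefin would need silicon on its fully substituted carbon), and Tamao–Fleming oxidation with retention turns C4–Si into C4–OH, so H-3a and HO-4 are both set cis to O-8 (trans ring fusion, 4α-OH).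

Step 9
Reactants: 16 (3aS,4S,8R,8aS)-3,3-(ethylenedioxy)-6,8a-dimethyl-1,2,3,3a,4,5,8,8a-octahydroazulene-4,8-diol
Product: 17 (3aS,4S,8R,8aS)-4,8-dihydroxy-6,8a-dimethyl-2,3a,4,5,8,8a-hexahydroazulen-3(1H)-one
Conditions: PPTS (cat.), acetone/H2O (10:1), 40 °C
Reagents that add atoms: water, O
Why: Mild acid-catalysed ketal hydrolysis unmasks the C3 ketone; pyridinium tosylate should be too weak to ionise the allylic alcohol or enolise the ketone toward C3a, so the new ring-fusion centre is kept.

Step 10
Reactants: 17 (3aS,4S,8R,8aS)-4,8-dihydroxy-6,8a-dimethyl-2,3a,4,5,8,8a-hexahydroazulen-3(1H)-one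
Product: 18 (3R,3aS,4S,8R,8aS)-6,8a-dimethyl-3-(propan-2-yl)-1,2,3,3a,4,5,8,8a-octahydroazulene-3,4,8-triol
Conditions: i-PrMgCl (excess), anhydrous CeCl3, THF, −78 → 0 °C
Reagents that add atoms: isopropylmagnesium chloride, CC(C)[Mg]Cl
Why: Organocerium 1,2-addition (low basicity suppresses enolisation, retro-aldol cleavage and β-hydride reduction) should occur on the α-face of the cyclopentanone, anti to the C4 branch on C3a and to the 8a-methyl that both shield the β-face, giving the 3β-hydroxy-3α-isopropyl centre (3R).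

Step 11
Reactants: 18 (3R,3aS,4S,8R,8aS)-6,8a-dimethyl-3-(propan-2-yl)-1,2,3,3a,4,5,8,8a-octahydroazulene-3,4,8-triol
Product: 19 (3R,3aS,4S,8R,8aS)-3,8-dihydroxy-6,8a-dimethyl-3-(propan-2-yl)-1,2,3,3a,4,5,8,8a-octahydroazulen-4-yl 4-methoxybenzoate
Conditions: 4-methoxybenzoyl chloride (1.05 equiv), Et3N, DMAP (cat.), CH2Cl2, 0 °C
Reagents that add atoms: 4-methoxybenzoyl chloride, COc1ccc(cc1)C(Cl)=O
Why: DMAP-catalysed acylation with one equivalent of acid chloride at low temperature should take the secondary 4-OH, which is less shielded than the 8-OH (neopentylic to quaternary C8a and flanked by the trisubstituted olefin) and far more reactive than the tertiary 3-OH; no stereocentre is touched.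

Step 12
Reactants: 19 (3R,3aS,4S,8R,8aS)-3,8-dihydroxy-6,8a-dimethyl-3-(propan-2-yl)-1,2,3,3a,4,5,8,8a-octahydroazulen-4-yl 4-methoxybenzoate
Product: 20 (3R,3aS,4S,8R,8aS)-8-(acetyloxy)-3-hydroxy-6,8a-dimethyl-3-(propan-2-yl)-1,2,3,3a,4,5,8,8a-octahydroazulen-4-yl 4-methoxybenzoate
Conditions: Ac2O, Et3N, DMAP (cat.), CH2Cl2, rt
Reagents that add atoms: acetic anhydride, CC(=O)OC(C)=O
Why: DMAP-catalysed acetylation of the remaining secondary hydroxyl; the tertiary 3-OH does not acylate under these conditions, and the basic medium avoids ionisation of the allylic ester.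

**Compound list**

1 | prop-2-yn-1-ol | C#CCO | starting material
2 | bromomagnesium (Z)-3-(bromomagnesio)-2-methylprop-2-en-1-olate | Br[Mg]OC/C(C)=C\[Mg]Br | intermediate
3 | (Z)-3-iodo-2-methylprop-2-en-1-ol | OC/C(C)=C\I | intermediate
4 | 2-bromo-3-methylcyclopent-2-en-1-one | CC1=C(Br)C(=O)CC1 | starting material
5 | 6-bromo-7-methyl-1,4-dioxaspiro[4.4]non-6-ene | BrC1=C(C)CCC12OCCO2 | intermediate
6 | (7-methyl-1,4-dioxaspiro[4.4]non-6-en-6-yl)lithium | [Li]C1=C(C)CCC12OCCO2 | intermediate
7 | lithium triisopropoxy(7-methyl-1,4-dioxaspiro[4.4]non-6-en-6-yl)borate | CC(C)O[B-](OC(C)C)(OC(C)C)C1=C(C)CCC12OCCO2.[Li+] | intermediate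
8 | (2Z)-2-methyl-3-(7-methyl-1,4-dioxaspiro[4.4]non-6-en-6-yl)prop-2-en-1-ol | OC/C(C)=C\C1=C(C)CCC12OCCO2 | intermediate
9 | [(1S,2R)-1-methyl-2-(7-methyl-1,4-dioxaspiro[4.4]non-6-en-6-yl)cyclopropyl]methanol | C[C@]1(CO)C[C@H]1C2=C(C)CCC23OCCO3 | intermediate
10 | (1S,2R)-1-methyl-2-(7-methyl-1,4-dioxaspiro[4.4]non-6-en-6-yl)cyclopropane-1-carbaldehyde | C[C@]1(C=O)C[C@H]1C2=C(C)CCC23OCCO3 | intermediate
11 | 4,4,5,5-tetramethyl-2-{(E)-2-[(1R,2R)-1-methyl-2-(7-methyl-1,4-dioxaspiro[4.4]non-6-en-6-yl)cyclopropyl]ethenyl}-1,3,2-dioxaborolane | C[C@]1(/C=C/B4OC(C)(C)C(C)(C)O4)C[C@H]1C2=C(C)CCC23OCCO3 | intermediate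
12 | 2-[(8R,8aR)-3,3-(ethylenedioxy)-6,8a-dimethyl-1,2,3,5,8,8a-hexahydroazulen-8-yl]-4,4,5,5-tetramethyl-1,3,2-dioxaborolane | CC1(C)OB(OC1(C)C)[C@@H]2C=C(C)CC=C3C4(OCCO4)CC[C@]23C | intermediate
13 | (8R,8aS)-3,3-(ethylenedioxy)-6,8a-dimethyl-1,2,3,5,8,8a-hexahydroazulen-8-ol | O[C@@H]1C=C(C)CC=C2C3(OCCO3)CC[C@]12C | intermediate
14 | {[(8R,8aS)-3,3-(ethylenedioxy)-6,8a-dimethyl-1,2,3,5,8,8a-hexahydroazulen-8-yl]oxy}dimethylsilane | C[SiH](C)O[C@@H]1C=C(C)CC=C2C3(OCCO3)CC[C@]12C | intermediate
15 | (3aR,4S,8R,8aS)-3,3-(ethylenedioxy)-6,8a-dimethyl-1,2,3,3a,4,5,8,8a-octahydroazulene bridged from C4 to O8 by a dimethylsilylene group on the α-face (H-3a α) | C[Si]4(C)[C@H]1CC(C)=C[C@@H](O4)[C@@]2(C)CCC3(OCCO3)[C@H]12 | intermediate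
16 | (3aS,4S,8R,8aS)-3,3-(ethylenedioxy)-6,8a-dimethyl-1,2,3,3a,4,5,8,8a-octahydroazulene-4,8-diol | O[C@H]1CC(C)=C[C@@H](O)[C@@]2(C)CCC3(OCCO3)[C@H]12 | intermediate
17 | (3aS,4S,8R,8aS)-4,8-dihydroxy-6,8a-dimethyl-2,3a,4,5,8,8a-hexahydroazulen-3(1H)-one | O[C@H]1CC(C)=C[C@@H](O)[C@@]2(C)CCC(=O)[C@H]12 | intermediate
18 | (3R,3aS,4S,8R,8aS)-6,8a-dimethyl-3-(propan-2-yl)-1,2,3,3a,4,5,8,8a-octahydroazulene-3,4,8-triol | O[C@H]1CC(C)=C[C@@H](O)[C@@]2(C)CC[C@@](O)(C(C)C)[C@H]12 | intermediate
19 | (3R,3aS,4S,8R,8aS)-3,8-dihydroxy-6,8a-dimethyl-3-(propan-2-yl)-1,2,3,3a,4,5,8,8a-octahydroazulen-4-yl 4-methoxybenzoate | COc1ccc(cc1)C(=O)O[C@H]1CC(C)=C[C@@H](O)[C@@]2(C)CC[C@@](O)(C(C)C)[C@H]12 | intermediate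
20 | (3R,3aS,4S,8R,8aS)-8-(acetyloxy)-3-hydroxy-6,8a-dimethyl-3-(propan-2-yl)-1,2,3,3a,4,5,8,8a-octahydroazulen-4-yl 4-methoxybenzoate (CNP0256979.2) | COc1ccc(cc1)C(=O)O[C@H]1CC(C)=C[C@@H](OC(C)=O)[C@@]2(C)CC[C@@](O)(C(C)C)[C@H]12 | target

**Step count and risks**

Total step count: 12. Longest linear sequence: 11 steps (4 → 20 through steps 2–12; equally 1 → 20 through steps 1 and 3–12).

Steps most likely to fail:

1. Step 8. The platinum hydride may fail to insert the hindered trisubstituted C3a=C4 olefin, may isomerise it, or may engage the allylic C6=C7 olefin, and the Si–O tether may redistribute. The fallback sets out from 13 and comes back at 17. Hydrolysis of the ketal (PPTS, wet acetone) should give the cross-conjugated (8R,8aS)-8-hydroxy-6,8a-dimethyl-1,2,8,8a-tetrahydroazulen-3(5H)-one F1. Copper(I)-catalysed conjugate borylation of its enone (B2pin2, CuCl, NaOt-Bu, a chiral bisphosphine whose sense is matched to α-face attack at C4, MeOH as proton source) should give (3aR,4S,8R,8aS)-8-hydroxy-6,8a-dimethyl-4-(4,4,5,5-tetramethyl-1,3,2-dioxaborolan-2-yl)-2,3a,4,5,8,8a-hexahydroazulen-3(1H)-one F2; here C4 is set by the catalyst and C3a by protonation of the enolate from the face opposite the 8a-methyl. Oxidation with retention (NaBO3, THF/H2O) then leads to keto diol 17.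

2. Step 7. The inside methyl of the cyclopentene terminus raises the barrier; at the temperature needed the allylic boronate may undergo 1,3-boron shift or protodeboronation before oxidation, and one-centre epimerisation of the cyclopropane may begin. The fallback sets out from 11 and comes back at 13, carrying oxygen instead of boron through the rearrangement. Copper(II)-promoted oxidative C–O coupling of the alkenylboronate with 4-methoxybenzyl alcohol (Cu(OAc)2, Et3N, air; Chan–Lam type, retention of the E geometry) should give 6-{(1R,2S)-2-[(E)-2-(4-methoxybenzyloxy)ethenyl]-2-methylcyclopropyl}-7-methyl-1,4-dioxaspiro[4.4]non-6-ene F3. Its thermal rearrangement (toluene, 80–110 °C; the enol-ether class is the best documented for this rearrangement) should give (8R,8aS)-3,3-(ethylenedioxy)-8-[(4-methoxybenzyl)oxy]-6,8a-dimethyl-1,2,3,5,8,8a-hexahydroazulene F4, and DDQ in buffered CH2Cl2/H2O releases alcohol 13.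

3. Step 11. Site selection between the two secondary hydroxyls may be poor, giving acylation at O-8 or at both. The fallback sets out from 18 and comes back at 20, fixing the order by a transient boronate. Condensation with phenylboronic acid (toluene, 4 Å MS) should tie the tertiary 3-OH and secondary 4-OH into the six-membered cyclic 3,4-O-phenylboronate of triol 18 F5. Ac2O/pyridine/DMAP then acetylates the only free hydroxyl to the 8-O-acetyl 3,4-O-phenylboronate F6. A wash with aqueous sorbitol/Na2CO3 releases (3R,3aS,4S,8R,8aS)-3,4-dihydroxy-6,8a-dimethyl-3-(propan-2-yl)-1,2,3,3a,4,5,8,8a-octahydroazulen-8-yl acetate F7, and Steglich esterification (4-methoxybenzoic acid, DCC, DMAP) of its single secondary hydroxyl gives 20.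

Further compounds
F1 | step 8 | (8R,8aS)-8-hydroxy-6,8a-dimethyl-1,2,8,8a-tetrahydroazulen-3(5H)-one | O[C@@H]1C=C(C)CC=C2C(=O)CC[C@]12C
F2 | step 8 | (3aR,4S,8R,8aS)-8-hydroxy-6,8a-dimethyl-4-(4,4,5,5-tetramethyl-1,3,2-dioxaborolan-2-yl)-2,3a,4,5,8,8a-hexahydroazulen-3(1H)-one | CC1(C)OB(OC1(C)C)[C@H]2CC(C)=C[C@@H](O)[C@@]3(C)CCC(=O)[C@H]23
F3 | step 7 | 6-{(1R,2S)-2-[(E)-2-(4-methoxybenzyloxy)ethenyl]-2-methylcyclopropyl}-7-methyl-1,4-dioxaspiro[4.4]non-6-ene | C[C@]1(/C=C/OCc4ccc(OC)cc4)C[C@H]1C2=C(C)CCC23OCCO3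
F4 | step 7 | (8R,8aS)-3,3-(ethylenedioxy)-8-[(4-methoxybenzyl)oxy]-6,8a-dimethyl-1,2,3,5,8,8a-hexahydroazulene | COc1ccc(CO[C@@H]2C=C(C)CC=C3C4(OCCO4)CC[C@]23C)cc1
F5 | step 11 | cyclic 3,4-O-phenylboronate of triol 18 | c1ccccc1B2O[C@H]3CC(C)=C[C@@H](O)[C@@]4(C)CC[C@@](O2)(C(C)C)[C@H]34
F6 | step 11 | 8-O-acetyl 3,4-O-phenylboronate of triol 18 | c1ccccc1B2O[C@H]3CC(C)=C[C@@H](OC(C)=O)[C@@]4(C)CC[C@@](O2)(C(C)C)[C@H]34
F7 | step 11 | (3R,3aS,4S,8R,8aS)-3,4-dihydroxy-6,8a-dimethyl-3-(propan-2-yl)-1,2,3,3a,4,5,8,8a-octahydroazulen-8-yl acetate | O[C@H]1CC(C)=C[C@@H](OC(C)=O)[C@@]2(C)CC[C@@](O)(C(C)C)[C@H]12
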